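## Analysis of the target

The target (26) is a 6H-isochromen-6-one (azaphilone): pyran ring A (C1, O2, C3, C4, C4a, C8a) is fused through C4a and C8a to carbocyclic ring B (C4a, C5, C6, C7, C8, C8a). The chromophore is the cross-conjugated system C1=C8a, C3=C4, C4a=C5, C6=O, extended at C3 by an (E)-acrylic acid. The only two stereocentres are adjacent on ring B: C7 (R) is a tertiary alcohol carrying the methyl group, and C8 (R) is a secondary carbinol esterified by 2,4-dihydroxy-6-methylbenzoic (orsellinic) acid; their oxygen atoms are cis. Sensitive points are the vinylogous pyrylium character (C1 is electrophilic towards amines and strong base), the C8–O bond allylic to the C1=C8a enol ether, the α-ketol at C6/C7, the hindered di-ortho-substituted aryl ester, and the free acid and phenols. The difficulty is that ring B is a non-aromatic, tri-oxygenated ring in which C8 is a carbinol and not a ketone, so dearomatisation of an arene would give the wrong oxidation level at C8 and no handle on the C7/C8 relationship. The chromophore must also be unveiled late and under mild conditions. The plan rests on ring A: with its substituted C3 next to O2 it is, one oxidation level up at C1, a 2-pyranone, the annulation product of a cyclohexenecarboxylic acid (carboxyl carbon = C1 on C8a, vinylic C4a–H) and a two-carbon acyl carbene unit that brings C4, C3 and the side chain.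

## Retrosynthetic reasoning

**Protecting groups and aryl ester (26 ⇒ 25 ⇒ 24 ⇒ 20 + 23).** The acid and the phenols are released last, from the tert-butyl ester 25 and the bis-silyl ether 24. The aryl ester C–O bond is then cut to diol 20 and acid chloride 23. This is the convergent cut: the secondary C8 hydroxyl can be told apart from the tertiary C7 hydroxyl, and the C8–O bond itself is never broken. Acid chloride 23 goes back through silyl ester 22 to orsellinic acid (21).

**Chromophore (20 ⇒ 18 ⇒ 17 ⇒ 16 ⇒ 15 ⇒ 14).** The trienone is the conjugate base of a 6-oxo pyrylium ion, so it is traced to ketone 18, in which C1 is held as a methyl acetal and the diol as an acetonide. Acid should ionise C1, C5 then loses a proton, and the diol is freed. Ketone 18 comes from alcohol 17 and silyl ether 16. The acetal 16 is needed because the C1 lactol 15, the reduction product of pyranone 14, would not survive oxidation at C6. The order is therefore: lower C1, mask it, then raise C6.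

**Ring A (14 ⇒ 9 + 12).** Two bonds of the 2-pyranone are cut, C4–C4a and O2–C3, giving the ring B acid 9 and the fumaroyl sulfoxonium ylide 12. All carbons of ring A and the complete side chain arrive in one step. The carboxyl group directs the metal to C4a–H and then becomes C1 and O2. The forward reaction has to achieve C–H insertion of an acyl carbene and lactonisation with dehydration, without moving the C4a=C8a double bond.

**Ylide (12 ⇒ 10).** The ylide is the acylation product of a sulfoxonium methylide with the activated form 11 of mono-tert-butyl fumarate (10). The tert-butyl ester is kept to the end because it resists hydride and fluoride.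

**Carboxyl group (9 ⇒ 8 ⇒ 6).** The C8a–C1 bond is cut to enol triflate 8, and the triflate to ketone 6 by regioselective enolisation towards C4a. Carbonylation gives the acid directly and fixes the double bond at C4a=C8a. An acyclic assembly closed by ring-closing metathesis would instead have to create C8 by addition to a neopentyl-type aldehyde next to the quaternary C7, with weak 1,2-induction, and was not used.

**Diol (6 ⇒ 5 ⇒ 4).** The C7–O and C8–O bonds are cut together: a syn-dihydroxylation of enone 4 gives the cis-diol in one step. The silyloxy group at C6 directs it to the opposite face, so a single, easily made stereocentre relays its configuration to C7 and C8 and is erased later, when C6 becomes the ketone.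

**Enone (4 ⇒ 3 ⇒ 2 ⇒ 1).** The enone carbonyl (the future C8a) comes from allylic oxidation of silyl ether 3. The C6 stereocentre comes from catalytic enantioselective reduction of commercial 2-methylcyclohex-2-en-1-one (1) to alcohol 2.

## Alternatives that were turned down

**Alternative 1:** Ring B is cut at C6–C7 and C5–C4a. A [4+2] cycloaddition joins the furan A1 (its ring carbons become C7, C8, C8a and C4a, its oxygen the C7 hydroxyl) with 2-bromoacrolein A2 (C5 and C6) under a chiral boron Lewis acid, giving the oxanorbornene A3.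
- For: one catalytic step closes ring B and sets the quaternary C7 absolutely. On this point it is stronger than the chosen key step, which makes no stereocentre, and the route to A3 is very short.
- Against: in A3, C8 is an unoxygenated alkene carbon, so the C8 carbinol cis to O7 still has to be made. The bridgehead methyl on C4a has to be turned into C4 and joined to C3 and the acrylate, so ring A is not built at all. The bromo aldehyde has to be degraded by one carbon to the C6 ketone. 2,5-Disubstituted furans are sluggish, reversible dienes, and regio-, exo/endo and facial selectivity must all be right at once. Opening the oxygen bridge invites aromatisation of ring B.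
- Comparison: the chosen route offers less stereochemical content in its key step, but that step delivers every carbon of ring A onto a ring B whose three oxygenated carbons are already in place.

**Alternative 2:** Both rings are cut at once, at C8a–C4a and O2–C3. The acyclic formyl diketone A4, carrying a conjugated diyne, is treated with mild base. Its 1,3-dicarbonyl carbon adds 6-endo to the ynone and the enol oxygen then adds 6-endo to the second alkyne, giving the 6,8-dione A5.
- For: the most convergent option. It reaches the chromophore with no redox adjustment at C1 or C6, and it is probably shorter than the chosen route.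
- Against: A5 has a ketone at C8 and the silyl ether on O7, whereas 26 needs a C8 carbinol cis to a free C7 hydroxyl. That calls for a 1,2-reduction that distinguishes the C8 from the C6 carbonyl (both vinylogous esters) and one face from the other, inside a chromophore that is itself electrophilic. A4 is a fragile polyfunctional Michael acceptor with a quaternary α-silyloxy carbon between two ketones (retro-Claisen cleavage under base), and 5-exo closures compete with both 6-endo closures.
- Comparison: the chosen route is longer, but it fixes C8 by a cis-dihydroxylation before any sensitive unsaturation exists.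

**Alternative 3:** The disconnection lies in the orsellinate, not in the core. Thermolysis of the diketo-dioxinone A6 gives a triketo acylketene, which the C8 hydroxyl of the diol core A7 (identical with 20) captures. Aldol condensation and dehydration of the resulting trioxooctanoate then build the arene, giving the tert-butyl ester A8 (identical with 25).
- For: a ketene is unhindered, so the difficult acylation with a di-ortho-substituted benzoyl electrophile is avoided, and no phenol protection is needed. On both points it is stronger than steps 15 to 18 of the chosen route.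
- Against: it says nothing about how the bicyclic diol is made, so it presupposes a core synthesis such as the one chosen. It exposes the azaphilone to about 110 °C and then to base for the aromatisation, and A6 needs its own synthesis.
- Comparison: the chosen route uses commercial orsellinic acid and a standard acylation. Alternative 3 is kept as the fallback for step 17.

Key step: step 9

Assumption: the dextrorotatory natural product is taken to be the (7R,8R) isomer encoded in the SMILES (O7 and O8 cis); the locants C1–C8a of the isochromene core are used for all intermediates.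

## Route

**Step 1**
Reactants: 1 2-methylcyclohex-2-en-1-one
Product: 2 (R)-2-methylcyclohex-2-en-1-ol
Conditions: (S)-2-methyl-CBS-oxazaborolidine (10 mol %), BH3·SMe2, THF, −30 °C; MeOH quench
Reagents that add atoms: none
Why: Corey–Bakshi–Shibata reduction; the α-methylvinyl side of the enone acts as the large group, so the (S)-catalyst is expected to give the (R)-allylic alcohol, as is usual for 2-substituted cyclohexenones. This carbinol becomes C6 and relays its configuration to C7 and C8 in step 4.

**Step 2**
Reactants: 2 (R)-2-methylcyclohex-2-en-1-ol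
Product: 3 (R)-tert-butyldimethyl[(2-methylcyclohex-2-en-1-yl)oxy]silane
Conditions: TBSCl, imidazole, DMF, rt
Reagents that add atoms: tert-butyldimethylsilyl chloride, CC(C)(C)[Si](C)(C)Cl
Why: Standard silylation of a secondary allylic alcohol; the bulky ether later shields one ring face and is carried to step 12.

**Step 3**
Reactants: 3 (R)-tert-butyldimethyl[(2-methylcyclohex-2-en-1-yl)oxy]silane
Product: 4 (R)-4-(tert-butyldimethylsilyloxy)-3-methylcyclohex-2-en-1-one
Conditions: CrO3, 3,5-dimethylpyrazole, CH2Cl2, −20 °C
Reagents that add atoms: chromium trioxide, O=[Cr](=O)=O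
Why: Allylic oxidation of a cycloalkene to the enone with the CrO3–3,5-dimethylpyrazole complex, a known way from cyclohexenyl silyl ethers to 4-silyloxy enones. The ring methylene remote from the silyl ether (the future C8a) is the accessible allylic position; the C–H at C6 is tertiary and shielded, and the methyl group is primary.

**Step 4**
Reactants: 4 (R)-4-(tert-butyldimethylsilyloxy)-3-methylcyclohex-2-en-1-one
Product: 5 (2S,3R,4R)-4-(tert-butyldimethylsilyloxy)-2,3-dihydroxy-3-methylcyclohexan-1-one (2,3-diol cis, trans to the 4-silyloxy group)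
Conditions: OsO4 (5 mol %), N-methylmorpholine N-oxide, acetone–H2O, rt
Reagents that add atoms: osmium tetroxide (oxygen carrier), O=[Os](=O)(=O)=O; N-methylmorpholine N-oxide (terminal oxygen source), C[N+]1([O-])CCOCC1; water, O
Why: Upjohn dihydroxylation; syn addition of OsO4 to the enone double bond from the face anti to the neighbouring silyloxy group creates C7 and C8 together. The two new oxygen atoms are cis to each other and trans to O6, which with (R)-C6 is the configuration of 26.

**Step 5**
Reactants: 5 (2S,3R,4R)-4-(tert-butyldimethylsilyloxy)-2,3-dihydroxy-3-methylcyclohexan-1-one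
Product: 6 (3aS,7R,7aR)-7-(tert-butyldimethylsilyloxy)-2,2,7a-trimethyltetrahydro-1,3-benzodioxol-4(3aH)-one
Conditions: 2,2-dimethoxypropane, PPTS (cat.), acetone, rt
Reagents that add atoms: 2,2-dimethoxypropane, COC(C)(C)OC
Why: Acid-catalysed transketalisation; the cis-diol closes to the cis-fused dioxolane, which also blocks retro-aldol cleavage and β-elimination of the β-hydroxy ketone. The secondary silyl ether tolerates PPTS.

**Step 6**
Reactants: 6 (3aS,7R,7aR)-7-(tert-butyldimethylsilyloxy)-2,2,7a-trimethyltetrahydro-1,3-benzodioxol-4(3aH)-one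
Product: 8 (3aS,7R,7aR)-7-(tert-butyldimethylsilyloxy)-2,2,7a-trimethyl-3a,6,7,7a-tetrahydro-1,3-benzodioxol-4-yl trifluoromethanesulfonate, via lithium enolate 7 (not isolated)
Conditions: LiN(SiMe3)2, THF, −78 °C; then PhNTf2, −78 → 0 °C
Reagents that add atoms: N-phenylbis(trifluoromethanesulfonimide), O=S(=O)(N(c1ccccc1)S(=O)(=O)C(F)(F)F)C(F)(F)F
Why: Kinetic deprotonation by the hindered amide at the C4a methylene (the other α-position, C8, is a methine buried in the cis-fused dioxolane) and O-sulfonylation of the enolate; standard enol triflate synthesis. It places the double bond at C4a=C8a.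

**Step 7**
Reactants: 8 (3aS,7R,7aR)-7-(tert-butyldimethylsilyloxy)-2,2,7a-trimethyl-3a,6,7,7a-tetrahydro-1,3-benzodioxol-4-yl trifluoromethanesulfonate
Product: 9 (3aR,7R,7aR)-7-(tert-butyldimethylsilyloxy)-2,2,7a-trimethyl-3a,6,7,7a-tetrahydro-1,3-benzodioxole-4-carboxylic acid (ring B acid: carboxyl on C8a, 7,8-O-isopropylidene, 6-silyloxy)
Conditions: Pd(OAc)2 (5 mol %), PPh3 (10 mol %), CO (1 atm), KOAc, DMF, rt; aqueous work-up at pH 4
Reagents that add atoms: carbon monoxide, [C-]#[O+]; potassium acetate (oxygen nucleophile towards the acylpalladium), CC(=O)[O-].[K+]; water (hydrolysis of the mixed anhydride), O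
Why: Palladium-catalysed hydroxycarbonylation of an enol triflate: oxidative addition to zerovalent palladium, CO insertion, capture of the acylpalladium by acetate and hydrolysis of the mixed anhydride. The acid forms directly, so no ester saponification with its risk of vinylogous β-elimination of the C6 silyloxy group is needed.

**Step 8**
Reactants: 10 mono-tert-butyl fumarate [(E)-4-tert-butoxy-4-oxobut-2-enoic acid]
Product: 12 tert-butyl (E)-5-[dimethyl(oxo)-λ6-sulfanylidene]-4-oxopent-2-enoate, via acid chloride 11 (not isolated)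
Conditions: (COCl)2, DMF (cat.), CH2Cl2, 0 °C → rt, evaporate; then Me3S(O)I/KOt-Bu (2.1 equiv, premixed in THF), −40 → 0 °C
Reagents that add atoms: trimethylsulfoxonium iodide, C[S+](C)(C)=O.[I-]
Why: Acylation of dimethylsulfoxonium methylide (the Corey–Chaykovsky reagent) by an acid chloride; the second equivalent of methylide deprotonates the acylsulfoxonium salt. At low temperature and without excess methylide, substitution at the acid chloride should outrun conjugate addition to the fumarate double bond, as with other unsaturated acid chlorides.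

**Step 9**
Reactants: 9 (3aR,7R,7aR)-7-(tert-butyldimethylsilyloxy)-2,2,7a-trimethyl-3a,6,7,7a-tetrahydro-1,3-benzodioxole-4-carboxylic acid; 12 tert-butyl (E)-5-[dimethyl(oxo)-λ6-sulfanylidene]-4-oxopent-2-enoate
Product: 14 tert-butyl (E)-3-[(6R,7R,8R)-6-(tert-butyldimethylsilyloxy)-7,8-(isopropylidenedioxy)-7-methyl-1-oxo-5,6,7,8-tetrahydro-1H-isochromen-3-yl]prop-2-enoate, via keto acid 13 (not isolated)
Conditions: [Cp*RhCl2]2 (4 mol %), AgSbF6 (16 mol %), NaOAc (30 mol %), 12 (1.5 equiv, slow addition), ClCH2CH2Cl, 70 °C
Reagents that add atoms: none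
Why: Proposed new method: carboxylate-assisted metalation of C4a–H, the only vinylic C–H β to the carboxyl group, by the cationic Cp*Rh species from [Cp*RhCl2]2 and AgSbF6 should give a five-membered rhodacycle; ylide 12 then binds through carbon, loses dimethyl sulfoxide to form a rhodium acyl carbene, and migratory insertion followed by protonation of the rhodium enolate forms the C4–C4a bond in keto acid 13. The carboxylate oxygen adds to the new C3 ketone in a 6-exo-trig closure and loss of water gives ring A as the 2-pyranone 14 (bond O2–C3). The closest known reactions are the annulation of benzoic acids with acyl sulfoxonium ylides to isocoumarins and the oxidative annulation of acrylic acids with alkynes to 2-pyranones under trivalent rhodium or divalent ruthenium; neither a cycloalkenecarboxylic acid as the C–H partner of an ylide nor an ylide carrying an enoate has been shown. No stereocentre is created, and C6, C7 and C8 are not at risk because none of them is α to a carbonyl group or part of the metallacycle. Site selectivity follows from the rhodacycle (C4a–H is the only C–H the carboxylate can reach through a five-membered transition state), and the regiochemistry is fixed because the ylide carbon can only become C4 and its acyl carbon C3. The step needs chemoselectivity for C–H insertion over O-alkylation of the acid by the protonated ylide and over conjugate addition of the alkenyl–rhodium bond to the enoate of 12 or 14; slow addition of 12, the acetate buffer and an aprotic solvent are chosen for this reason. The acetonide and the silyl ether keep the C4a=C8a double bond from moving towards C6 or C8 and should survive the buffered medium.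

**Step 10**
Reactants: 14 tert-butyl (E)-3-[(6R,7R,8R)-6-(tert-butyldimethylsilyloxy)-7,8-(isopropylidenedioxy)-7-methyl-1-oxo-5,6,7,8-tetrahydro-1H-isochromen-3-yl]prop-2-enoate
Product: 15 tert-butyl (E)-3-[(6R,7R,8R)-6-(tert-butyldimethylsilyloxy)-1-hydroxy-7,8-(isopropylidenedioxy)-7-methyl-5,6,7,8-tetrahydro-1H-isochromen-3-yl]prop-2-enoate (C1 epimers, in equilibrium with the ring-opened keto aldehyde)
Conditions: i-Bu2AlH (1.1 equiv), CH2Cl2, −78 °C; aq. potassium sodium tartrate work-up
Reagents that add atoms: none
Why: Partial reduction of a lactone to the lactol; the aluminium hemiacetal is stable at −78 °C until the quench. With one equivalent of hydride the hindered, conjugated tert-butyl ester is expected to react more slowly than the ring carbonyl; the crude lactol is taken on.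

**Step 11**
Reactants: 15 tert-butyl (E)-3-[(6R,7R,8R)-6-(tert-butyldimethylsilyloxy)-1-hydroxy-7,8-(isopropylidenedioxy)-7-methyl-5,6,7,8-tetrahydro-1H-isochromen-3-yl]prop-2-enoate
Product: 16 tert-butyl (E)-3-[(6R,7R,8R)-6-(tert-butyldimethylsilyloxy)-7,8-(isopropylidenedioxy)-1-methoxy-7-methyl-5,6,7,8-tetrahydro-1H-isochromen-3-yl]prop-2-enoate (C1 epimers)
Conditions: MeOH, PPTS (cat.), 3 Å molecular sieves, 0 °C
Reagents that add atoms: methanol, CO
Why: Acetalisation through the aromatic pyrylium ion, which forms easily from either lactol tautomer and is captured by methanol at C1, the less hindered α-position, so that the C3=C4–acrylate conjugation is kept. This masks the aldehyde level of C1 against the oxidant of step 13; PPTS at 0 °C should leave acetonide and silyl ether intact.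

**Step 12**
Reactants: 16 tert-butyl (E)-3-[(6R,7R,8R)-6-(tert-butyldimethylsilyloxy)-7,8-(isopropylidenedioxy)-1-methoxy-7-methyl-5,6,7,8-tetrahydro-1H-isochromen-3-yl]prop-2-enoate
Product: 17 tert-butyl (E)-3-[(6R,7S,8R)-6-hydroxy-7,8-(isopropylidenedioxy)-1-methoxy-7-methyl-5,6,7,8-tetrahydro-1H-isochromen-3-yl]prop-2-enoate (C1 epimers; the C7 descriptor changes by priority only)
Conditions: Bu4NF, THF, 0 °C
Reagents that add atoms: none
Why: Fluoride cleavage of the secondary silyl ether; acetal, acetonide and tert-butyl ester are inert to Bu4NF.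

**Step 13**
Reactants: 17 tert-butyl (E)-3-[(6R,7S,8R)-6-hydroxy-7,8-(isopropylidenedioxy)-1-methoxy-7-methyl-5,6,7,8-tetrahydro-1H-isochromen-3-yl]prop-2-enoate
Product: 18 tert-butyl (E)-3-[(7R,8R)-7,8-(isopropylidenedioxy)-1-methoxy-7-methyl-6-oxo-5,6,7,8-tetrahydro-1H-isochromen-3-yl]prop-2-enoate (C1 epimers)
Conditions: Dess–Martin periodinane, NaHCO3, CH2Cl2, 0 °C → rt
Reagents that add atoms: none
Why: Dess–Martin oxidation under buffered conditions gives the C6 ketone and removes the auxiliary stereocentre. The product has an acidic C5 methylene between the ketone and the dienyl ether and may begin to lose methanol, which is the course of step 14 in any case; it is used crude.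

**Step 14**
Reactants: 18 tert-butyl (E)-3-[(7R,8R)-7,8-(isopropylidenedioxy)-1-methoxy-7-methyl-6-oxo-5,6,7,8-tetrahydro-1H-isochromen-3-yl]prop-2-enoate
Product: 20 tert-butyl (E)-3-[(7R,8R)-7,8-dihydroxy-7-methyl-6-oxo-7,8-dihydro-6H-isochromen-3-yl]prop-2-enoate, via azaphilone acetonide 19 (not isolated)
Conditions: 1 M aq. HCl–THF (1:3), rt
Reagents that add atoms: none
Why: Acid ionises the C1 acetal to the pyrylium ion, whose γ-alkyl carbon C5 (also α to the ketone) loses a proton to give the 4-methylenepyran that is the azaphilone chromophore. C8 sits on a β-position of the pyrylium ring and cannot be deprotonated in this way, so its configuration is kept. Continued hydrolysis removes the acetonide by cleavage at the acetal carbon, not at C7 or C8, and the tert-butyl ester should tolerate dilute aqueous acid at room temperature.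

**Step 15**
Reactants: 21 orsellinic acid (2,4-dihydroxy-6-methylbenzoic acid)
Product: 22 tert-butyldimethylsilyl 2,4-bis(tert-butyldimethylsilyloxy)-6-methylbenzoate
Conditions: TBSCl (3.3 equiv), imidazole, DMF, rt
Reagents that add atoms: tert-butyldimethylsilyl chloride, CC(C)(C)[Si](C)(C)Cl
Why: Exhaustive silylation of both phenols and the carboxylic acid.

**Step 16**
Reactants: 22 tert-butyldimethylsilyl 2,4-bis(tert-butyldimethylsilyloxy)-6-methylbenzoate
Product: 23 2,4-bis(tert-butyldimethylsilyloxy)-6-methylbenzoyl chloride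
Conditions: (COCl)2, DMF (cat.), CH2Cl2, 0 °C → rt
Reagents that add atoms: oxalyl chloride, ClC(=O)C(Cl)=O
Why: A silyl ester reacts with oxalyl chloride and catalytic DMF to give the acid chloride and the volatile silyl chloride without free HCl, so the aryl silyl ethers are kept.

**Step 17**
Reactants: 20 tert-butyl (E)-3-[(7R,8R)-7,8-dihydroxy-7-methyl-6-oxo-7,8-dihydro-6H-isochromen-3-yl]prop-2-enoate; 23 2,4-bis(tert-butyldimethylsilyloxy)-6-methylbenzoyl chloride
Product: 24 (7R,8R)-3-[(E)-3-tert-butoxy-3-oxoprop-1-enyl]-7-hydroxy-7-methyl-6-oxo-7,8-dihydro-6H-isochromen-8-yl 2,4-bis(tert-butyldimethylsilyloxy)-6-methylbenzoate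
Conditions: Et3N, DMAP (0.3 equiv), CH2Cl2, 0 °C → rt
Reagents that add atoms: none
Why: DMAP-catalysed acylation through the acylpyridinium ion; the secondary C8 hydroxyl reacts while the tertiary C7 hydroxyl next to the ketone does not. The C8–O bond is not broken, so no stereocentre is touched.

**Step 18**
Reactants: 24 (7R,8R)-3-[(E)-3-tert-butoxy-3-oxoprop-1-enyl]-7-hydroxy-7-methyl-6-oxo-7,8-dihydro-6H-isochromen-8-yl 2,4-bis(tert-butyldimethylsilyloxy)-6-methylbenzoate
Product: 25 (7R,8R)-3-[(E)-3-tert-butoxy-3-oxoprop-1-enyl]-7-hydroxy-7-methyl-6-oxo-7,8-dihydro-6H-isochromen-8-yl 2,4-dihydroxy-6-methylbenzoate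
Conditions: HF·pyridine, THF, 0 °C → rt
Reagents that add atoms: none
Why: Fluoride cleavage of the two aryl silyl ethers, which the ortho/para ester group activates; the reagent is non-basic, and the chromophore and both esters are expected to tolerate it.

**Step 19**
Reactants: 25 (7R,8R)-3-[(E)-3-tert-butoxy-3-oxoprop-1-enyl]-7-hydroxy-7-methyl-6-oxo-7,8-dihydro-6H-isochromen-8-yl 2,4-dihydroxy-6-methylbenzoate
Product: 26 (E)-3-[(7R,8R)-8-(2,4-dihydroxy-6-methylbenzoyloxy)-7-hydroxy-7-methyl-6-oxo-7,8-dihydro-6H-isochromen-3-yl]prop-2-enoic acid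
Conditions: CF3CO2H–CH2Cl2 (1:4), 0 °C → rt
Reagents that add atoms: none
Why: Acidolysis of the tert-butyl ester with loss of 2-methylpropene; the chromophore is only protonated reversibly at the C6 carbonyl, which disfavours ionisation at C8, and the aryl ester should survive.

## Compound list

1 | 2-methylcyclohex-2-en-1-one | CC1=CCCCC1=O | starting material
2 | (R)-2-methylcyclohex-2-en-1-ol | CC1=CCCC[C@H]1O | intermediate
3 | (R)-tert-butyldimethyl[(2-methylcyclohex-2-en-1-yl)oxy]silane | CC1=CCCC[C@H]1O[Si](C)(C)C(C)(C)C | intermediate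
4 | (R)-4-(tert-butyldimethylsilyloxy)-3-methylcyclohex-2-en-1-one | CC1=CC(=O)CC[C@H]1O[Si](C)(C)C(C)(C)C | intermediate
5 | (2S,3R,4R)-4-(tert-butyldimethylsilyloxy)-2,3-dihydroxy-3-methylcyclohexan-1-one | O[C@@H]1C(=O)CC[C@@H](O[Si](C)(C)C(C)(C)C)[C@]1(C)O | intermediate
6 | (3aS,7R,7aR)-7-(tert-butyldimethylsilyloxy)-2,2,7a-trimethyltetrahydro-1,3-benzodioxol-4(3aH)-one | CC1(C)O[C@@H]2C(=O)CC[C@@H](O[Si](C)(C)C(C)(C)C)[C@]2(C)O1 | intermediate
7 | lithium enolate of 6 (O− on C8a, C4a=C8a) | CC1(C)O[C@@H]2C([O-])=CC[C@@H](O[Si](C)(C)C(C)(C)C)[C@]2(C)O1.[Li+] | intermediate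
8 | (3aS,7R,7aR)-7-(tert-butyldimethylsilyloxy)-2,2,7a-trimethyl-3a,6,7,7a-tetrahydro-1,3-benzodioxol-4-yl trifluoromethanesulfonate | CC1(C)O[C@@H]2C(OS(=O)(=O)C(F)(F)F)=CC[C@@H](O[Si](C)(C)C(C)(C)C)[C@]2(C)O1 | intermediate
9 | (3aR,7R,7aR)-7-(tert-butyldimethylsilyloxy)-2,2,7a-trimethyl-3a,6,7,7a-tetrahydro-1,3-benzodioxole-4-carboxylic acid | CC1(C)O[C@@H]2C(C(=O)O)=CC[C@@H](O[Si](C)(C)C(C)(C)C)[C@]2(C)O1 | intermediate
10 | mono-tert-butyl fumarate | OC(=O)/C=C/C(=O)OC(C)(C)C | starting material
11 | tert-butyl (E)-4-chloro-4-oxobut-2-enoate | ClC(=O)/C=C/C(=O)OC(C)(C)C | intermediate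
12 | tert-butyl (E)-5-[dimethyl(oxo)-λ6-sulfanylidene]-4-oxopent-2-enoate | CS(C)(=O)=CC(=O)/C=C/C(=O)OC(C)(C)C | intermediate
13 | (3aR,7R,7aR)-5-[(E)-5-tert-butoxy-2,5-dioxopent-3-en-1-yl]-7-(tert-butyldimethylsilyloxy)-2,2,7a-trimethyl-3a,6,7,7a-tetrahydro-1,3-benzodioxole-4-carboxylic acid | CC1(C)O[C@@H]2C(C(=O)O)=C(CC(=O)/C=C/C(=O)OC(C)(C)C)C[C@@H](O[Si](C)(C)C(C)(C)C)[C@]2(C)O1 | intermediate
14 | tert-butyl (E)-3-[(6R,7R,8R)-6-(tert-butyldimethylsilyloxy)-7,8-(isopropylidenedioxy)-7-methyl-1-oxo-5,6,7,8-tetrahydro-1H-isochromen-3-yl]prop-2-enoate | CC1(C)O[C@@H]2C3=C(C[C@@H](O[Si](C)(C)C(C)(C)C)[C@]2(C)O1)C=C(/C=C/C(=O)OC(C)(C)C)OC3=O | intermediate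
15 | tert-butyl (E)-3-[(6R,7R,8R)-6-(tert-butyldimethylsilyloxy)-1-hydroxy-7,8-(isopropylidenedioxy)-7-methyl-5,6,7,8-tetrahydro-1H-isochromen-3-yl]prop-2-enoate (C1 epimers) | CC1(C)O[C@@H]2C3=C(C[C@@H](O[Si](C)(C)C(C)(C)C)[C@]2(C)O1)C=C(/C=C/C(=O)OC(C)(C)C)OC3O | intermediate
16 | tert-butyl (E)-3-[(6R,7R,8R)-6-(tert-butyldimethylsilyloxy)-7,8-(isopropylidenedioxy)-1-methoxy-7-methyl-5,6,7,8-tetrahydro-1H-isochromen-3-yl]prop-2-enoate (C1 epimers) | CC1(C)O[C@@H]2C3=C(C[C@@H](O[Si](C)(C)C(C)(C)C)[C@]2(C)O1)C=C(/C=C/C(=O)OC(C)(C)C)OC3OC | intermediate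
17 | tert-butyl (E)-3-[(6R,7S,8R)-6-hydroxy-7,8-(isopropylidenedioxy)-1-methoxy-7-methyl-5,6,7,8-tetrahydro-1H-isochromen-3-yl]prop-2-enoate (C1 epimers) | CC1(C)O[C@@H]2C3=C(C[C@@H](O)[C@]2(C)O1)C=C(/C=C/C(=O)OC(C)(C)C)OC3OC | intermediate
18 | tert-butyl (E)-3-[(7R,8R)-7,8-(isopropylidenedioxy)-1-methoxy-7-methyl-6-oxo-5,6,7,8-tetrahydro-1H-isochromen-3-yl]prop-2-enoate (C1 epimers) | CC1(C)O[C@@H]2C3=C(CC(=O)[C@]2(C)O1)C=C(/C=C/C(=O)OC(C)(C)C)OC3OC | intermediate
19 | tert-butyl (E)-3-[(7R,8R)-7,8-(isopropylidenedioxy)-7-methyl-6-oxo-7,8-dihydro-6H-isochromen-3-yl]prop-2-enoate | CC1(C)O[C@@H]2C3=COC(/C=C/C(=O)OC(C)(C)C)=CC3=CC(=O)[C@]2(C)O1 | intermediate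
20 | tert-butyl (E)-3-[(7R,8R)-7,8-dihydroxy-7-methyl-6-oxo-7,8-dihydro-6H-isochromen-3-yl]prop-2-enoate | O[C@@H]1C2=COC(/C=C/C(=O)OC(C)(C)C)=CC2=CC(=O)[C@]1(C)O | intermediate
21 | orsellinic acid | Cc1cc(O)cc(O)c1C(=O)O | starting material
22 | tert-butyldimethylsilyl 2,4-bis(tert-butyldimethylsilyloxy)-6-methylbenzoate | Cc1cc(O[Si](C)(C)C(C)(C)C)cc(O[Si](C)(C)C(C)(C)C)c1C(=O)O[Si](C)(C)C(C)(C)C | intermediate
23 | 2,4-bis(tert-butyldimethylsilyloxy)-6-methylbenzoyl chloride | Cc1cc(O[Si](C)(C)C(C)(C)C)cc(O[Si](C)(C)C(C)(C)C)c1C(Cl)=O | intermediate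
24 | (7R,8R)-3-[(E)-3-tert-butoxy-3-oxoprop-1-enyl]-7-hydroxy-7-methyl-6-oxo-7,8-dihydro-6H-isochromen-8-yl 2,4-bis(tert-butyldimethylsilyloxy)-6-methylbenzoate | Cc1cc(O[Si](C)(C)C(C)(C)C)cc(O[Si](C)(C)C(C)(C)C)c1C(=O)O[C@@H]1C2=COC(/C=C/C(=O)OC(C)(C)C)=CC2=CC(=O)[C@]1(C)O | intermediate
25 | (7R,8R)-3-[(E)-3-tert-butoxy-3-oxoprop-1-enyl]-7-hydroxy-7-methyl-6-oxo-7,8-dihydro-6H-isochromen-8-yl 2,4-dihydroxy-6-methylbenzoate | Cc1cc(O)cc(O)c1C(=O)O[C@@H]1C2=COC(/C=C/C(=O)OC(C)(C)C)=CC2=CC(=O)[C@]1(C)O | intermediate
26 | (E)-3-[(7R,8R)-8-(2,4-dihydroxy-6-methylbenzoyloxy)-7-hydroxy-7-methyl-6-oxo-7,8-dihydro-6H-isochromen-3-yl]prop-2-enoic acid | Cc1cc(O)cc(O)c1C(=O)O[C@@H]1C2=COC(/C=C/C(=O)O)=CC2=CC(=O)[C@]1(C)O | target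

## Step count and least certain steps

Total: 19 steps. Longest linear sequence: 16 steps (1 → 9 by steps 1–7, then steps 9–14 and 17–19).

**Step 9 (key step).** The acid may be O-alkylated by the protonated ylide (loss of dimethyl sulfoxide from the sulfoxonium carboxylate) faster than C–H metalation occurs. The alkenyl–rhodium bond may add in conjugate fashion to the enoate instead of forming the carbene, or the lactonisation may stall at 13 under a buffer mild enough for the acetonide. The fallback uses the known oxidative annulation of acrylic-type acids with internal alkynes to 2-pyranones. It sets out from 9, which is heated with tert-butyl (E)-5-(trimethylsilyl)pent-2-en-4-ynoate F1 (from Wittig olefination of 3-(trimethylsilyl)prop-2-ynal with Ph3P=CHCO2t-Bu), [Cp*RhCl2]2 and Cu(OAc)2 in DMF. As is usual for enynes, the alkenyl-bearing alkyne carbon should end up next to oxygen, giving the 4-trimethylsilyl pyranone F2. Protodesilylation at C4, the β-carbon of the ring enol ether, with Bu4NF buffered by acetic acid at 0 °C returns to 14.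

**Step 10.** Hydride may be consumed by the tert-butyl enoate or delivered in conjugate fashion to the dienyl lactone, and the ring-opened aldehyde tautomer may be reduced further. The fallback sets out from 14 and avoids aluminium hydrides. O-Methylation of the pyranone carbonyl with Me3OBF4 (hindered pyridine base, CH2Cl2) gives the 1-methoxy-5,6,7,8-tetrahydroisochromenylium tetrafluoroborate F3. NaBH4 at −78 °C, which does not touch the tert-butyl ester, is then expected to add hydride to the alkoxy-bearing α-carbon C1 and give the acetal directly, so the route is rejoined at 16.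

**Step 14.** Acid mild enough to keep the tert-butyl ester may not complete hydrolysis of the acetonide next to the ketone, and more forcing acid would strip the ester in part and give mixtures. The fallback sets out from 18 and lets everything go: aqueous CF3CO2H removes methanol, acetonide and tert-butyl group to give (E)-3-[(7R,8R)-7,8-dihydroxy-7-methyl-6-oxo-7,8-dihydro-6H-isochromen-3-yl]prop-2-enoic acid F4. The acid is capped with TBSCl (1 equiv)/imidazole as its tert-butyldimethylsilyl ester F5. Acylation with 23 as in step 17 gives the tris-silyl compound F6, and HF·pyridine removes all three silyl groups, so the route is rejoined at 26.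

**Step 17.** The di-ortho-substituted acyl chloride may react too slowly with the hindered C8 hydroxyl, so that silyl transfer or decomposition of the base-sensitive diol competes. The fallback changes the bond-forming principle to ketene capture and builds the arene afterwards. It sets out from 20, which is heated in toluene with 6-(2,4-dioxopentyl)-2,2-dimethyl-4H-1,3-dioxin-4-one F7 (from the dienolate of 2,2,6-trimethyl-4H-1,3-dioxin-4-one and an acetoacetyl donor). The released acylketene is trapped at O8 to give the 3,5,7-trioxooctanoate F8, and mild base followed by acid (aldol condensation, dehydration) forms the orsellinate, returning to the route at 25.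

**Step 6.** Enolisation may take place in part towards C8, which would expel the C7 oxygen (β-elimination) or scramble C8. The fallback uses the Shapiro reaction and sets out from 6. Condensation with 2,4,6-triisopropylbenzenesulfonyl hydrazide gives the hydrazone F9. Two equivalents of n-BuLi deprotonate the less substituted α-carbon (C4a) and generate the C8a alkenyllithium with loss of nitrogen and sulfinate. Carboxylation with CO2 returns directly to 9.

## Further compounds

F1 | step 9 | tert-butyl (E)-5-(trimethylsilyl)pent-2-en-4-ynoate | C[Si](C)(C)C#C/C=C/C(=O)OC(C)(C)C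
F2 | step 9 | tert-butyl (E)-3-[(6R,7R,8R)-6-(tert-butyldimethylsilyloxy)-7,8-(isopropylidenedioxy)-7-methyl-1-oxo-4-(trimethylsilyl)-5,6,7,8-tetrahydro-1H-isochromen-3-yl]prop-2-enoate | CC1(C)O[C@@H]2C3=C(C[C@@H](O[Si](C)(C)C(C)(C)C)[C@]2(C)O1)C([Si](C)(C)C)=C(/C=C/C(=O)OC(C)(C)C)OC3=O
F3 | step 10 | 3-[(E)-3-tert-butoxy-3-oxoprop-1-enyl]-6-(tert-butyldimethylsilyloxy)-7,8-(isopropylidenedioxy)-1-methoxy-7-methyl-5,6,7,8-tetrahydroisochromenylium tetrafluoroborate (C6, C7, C8 as in 14) | CC1(C)O[C@@H]2c3c(C[C@@H](O[Si](C)(C)C(C)(C)C)[C@]2(C)O1)cc(/C=C/C(=O)OC(C)(C)C)[o+]c3OC.F[B-](F)(F)F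
F4 | step 14 | (E)-3-[(7R,8R)-7,8-dihydroxy-7-methyl-6-oxo-7,8-dihydro-6H-isochromen-3-yl]prop-2-enoic acid | O[C@@H]1C2=COC(/C=C/C(=O)O)=CC2=CC(=O)[C@]1(C)O
F5 | step 14 | tert-butyldimethylsilyl (E)-3-[(7R,8R)-7,8-dihydroxy-7-methyl-6-oxo-7,8-dihydro-6H-isochromen-3-yl]prop-2-enoate | O[C@@H]1C2=COC(/C=C/C(=O)O[Si](C)(C)C(C)(C)C)=CC2=CC(=O)[C@]1(C)O
F6 | step 14 | (7R,8R)-3-[(E)-3-(tert-butyldimethylsilyloxy)-3-oxoprop-1-enyl]-7-hydroxy-7-methyl-6-oxo-7,8-dihydro-6H-isochromen-8-yl 2,4-bis(tert-butyldimethylsilyloxy)-6-methylbenzoate | Cc1cc(O[Si](C)(C)C(C)(C)C)cc(O[Si](C)(C)C(C)(C)C)c1C(=O)O[C@@H]1C2=COC(/C=C/C(=O)O[Si](C)(C)C(C)(C)C)=CC2=CC(=O)[C@]1(C)O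
F7 | step 17 | 6-(2,4-dioxopentyl)-2,2-dimethyl-4H-1,3-dioxin-4-one | CC(=O)CC(=O)CC1=CC(=O)OC(C)(C)O1
F8 | step 17 | (7R,8R)-3-[(E)-3-tert-butoxy-3-oxoprop-1-enyl]-7-hydroxy-7-methyl-6-oxo-7,8-dihydro-6H-isochromen-8-yl 3,5,7-trioxooctanoate | CC(=O)CC(=O)CC(=O)CC(=O)O[C@@H]1C2=COC(/C=C/C(=O)OC(C)(C)C)=CC2=CC(=O)[C@]1(C)O
F9 | step 6 | 2,4,6-triisopropylbenzenesulfonylhydrazone of 6 | CC1(C)O[C@@H]2C(=NNS(=O)(=O)c3c(C(C)C)cc(C(C)C)cc3C(C)C)CC[C@@H](O[Si](C)(C)C(C)(C)C)[C@]2(C)O1
A1 | alternative 1 | 3-[(tert-butyldimethylsilyloxy)methyl]-2,5-dimethylfuran | Cc1cc(CO[Si](C)(C)C(C)(C)C)c(C)o1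
A2 | alternative 1 | 2-bromoacrolein | C=C(Br)C=O
A3 | alternative 1 | 2-bromo-5-[(tert-butyldimethylsilyloxy)methyl]-1,4-dimethyl-7-oxabicyclo[2.2.1]hept-5-ene-2-carbaldehyde | O=C[C@@]1(Br)C[C@@]2(C)O[C@]1(C)C=C2CO[Si](C)(C)C(C)(C)C
A4 | alternative 2 | tert-butyl (E)-9-methyl-8,10,12-trioxo-9-(triethylsilyloxy)dodec-2-ene-4,6-diynoate (quaternary carbon as C7 of 26) | O=C(C#CC#C/C=C/C(=O)OC(C)(C)C)[C@](C(=O)CC=O)(C)O[Si](CC)(CC)CC
A5 | alternative 2 | tert-butyl (E)-3-[7-methyl-6,8-dioxo-7-(triethylsilyloxy)-7,8-dihydro-6H-isochromen-3-yl]prop-2-enoate (C7 as in 26) | O=C1C2=COC(/C=C/C(=O)OC(C)(C)C)=CC2=CC(=O)[C@]1(C)O[Si](CC)(CC)CC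
A6 | alternative 3 | 6-(2,4-dioxopentyl)-2,2-dimethyl-4H-1,3-dioxin-4-one | CC(=O)CC(=O)CC1=CC(=O)OC(C)(C)O1
A7 | alternative 3 | tert-butyl (E)-3-[(7R,8R)-7,8-dihydroxy-7-methyl-6-oxo-7,8-dihydro-6H-isochromen-3-yl]prop-2-enoate (same as 20) | O[C@@H]1C2=COC(/C=C/C(=O)OC(C)(C)C)=CC2=CC(=O)[C@]1(C)O
A8 | alternative 3 | tert-butyl ester of the target (same as 25) | Cc1cc(O)cc(O)c1C(=O)O[C@@H]1C2=COC(/C=C/C(=O)OC(C)(C)C)=CC2=CC(=O)[C@]1(C)O
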